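**Assumption:** the target is the single stereoisomer given by the SMILES: δ-lactone (5R,6R) (cis), side chain (2S,4R,6E), acyl part (2E,4E,6R). All compounds marked "starting material" are taken to be catalogue chemicals.

## Retrosynthetic overview

1. Final bond: the C2′=C3′ alkene of the dienoate, by Horner–Wadsworth–Emmons union of a lactone phosphonoacetate with a C6′-stereogenic enal, then desilylation.
2. The only ring of the target, the δ-lactone, is formed once: a 2-furyl carbinol is ring-expanded by light (singlet oxygen, then a photocatalytic redox isomerisation) to a 5-oxo-δ-lactone. The C5 carbinol then comes from substrate-controlled ketone reduction.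
3. The furyl carbinol comes from Felkin addition of a 2-furyl metal to (2S,4R,6E)-2,4,6-trimethyloct-6-enal.
4. That aldehyde comes from stereoinvertive sp3–sp3 coupling of L-lactate triflate with a Grignard reagent. The Grignard's C(sp3)–C(vinyl) bond is made by a photochemical nickel cross-electrophile coupling of (R)-1-bromo-3-chloro-2-methylpropane with (E)-2-bromobut-2-ene.
5. The enal comes from levoglucosenone: conjugate alkenylation anti to the anhydro bridge, Baeyer–Villiger oxidation, excision of the sugar end carbons, then SeO2 oxidation. The levoglucosenone bicycle is bought and dismantled, not built.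

## Route

**Step 1**
Reactants: 1 (2R)-1-bromo-3-chloro-2-methylpropane; 2 (2E)-2-bromobut-2-ene
Product: 3 (2E,5S)-6-chloro-3,5-dimethylhex-2-ene
Conditions: NiCl2·glyme (5 mol %), 4,4′-di-tert-butyl-2,2′-bipyridine (5 mol %), [Ir(dF(CF3)ppy)2(dtbbpy)]PF6 (1 mol %), (Me3Si)3SiH, Na2CO3, DME, blue LEDs, 25 °C
Reagents that add atoms: none
Why: Metallaphotoredox cross-electrophile coupling: the silyl radical abstracts Br (not Cl) from 1, the primary radical is captured by the alkenylnickel species from oxidative addition of 2, and reductive elimination forms the C(sp3)–C(sp2) bond with retention of the E geometry, while the stereocentre of 1 is not involved.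

**Step 2**
Reactants: 4 tert-butyl (2S)-2-hydroxypropanoate
Product: 5 tert-butyl (2S)-2-[(trifluoromethanesulfonyl)oxy]propanoate
Conditions: Tf2O, 2,6-lutidine, CH2Cl2, −78 → 0 °C
Reagents that add atoms: trifluoromethanesulfonic anhydride, O=S(=O)(OS(=O)(=O)C(F)(F)F)C(F)(F)F
Why: O-sulfonylation of the α-hydroxy ester breaks no bond at the stereocentre (retention) and gives a leaving group reactive enough for SN2 coupling.

**Step 3**
Reactants: 3 (2E,5S)-6-chloro-3,5-dimethylhex-2-ene; 5 tert-butyl (2S)-2-[(trifluoromethanesulfonyl)oxy]propanoate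
Product: 7 tert-butyl (2S,4R,6E)-2,4,6-trimethyloct-6-enoate, via Grignard reagent 6 (not isolated)
Conditions: Mg, THF, 65 °C; then 5, ZnCl2 (10 mol %), THF, 0 °C
Reagents that add atoms: none
Why: Zinc-catalysed enantiospecific sp3–sp3 coupling of an α-triflyloxy ester with a Grignard reagent (SN2 by the triorganozincate, clean inversion) turns the bought lactate centre into the (2S) methyl-bearing carbon, syn to the (4R) methyl carried in from 1.

**Step 4**
Reactants: 7 tert-butyl (2S,4R,6E)-2,4,6-trimethyloct-6-enoate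
Product: 8 (2S,4R,6E)-2,4,6-trimethyloct-6-enal
Conditions: iBu2AlH, CH2Cl2, −78 °C; Rochelle salt work-up
Reagents that add atoms: none
Why: Partial ester reduction by iBu2AlH at −78 °C (the tetrahedral aluminate collapses only on work-up) gives the aldehyde, which is used at once to avoid α-epimerisation.

**Step 5**
Reactants: 8 (2S,4R,6E)-2,4,6-trimethyloct-6-enal; 9 furan
Product: 12 (1R,2S,4R,6E)-1-(furan-2-yl)-2,4,6-trimethyloct-6-en-1-ol, via 2-furyllithium 10 (not isolated), via 2-furyltitanium triisopropoxide 11 (not isolated)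
Conditions: 9, nBuLi, THF, 0 °C; ClTi(OiPr)3, −78 °C; then 8, −78 → −20 °C
Reagents that add atoms: none
Why: Felkin–Anh-controlled 1,2-addition of a bulky, weakly basic aryltitanium reagent to the α-methyl aldehyde (attack anti to the large CH2R arm) gives the 1,2-syn carbinol, new C1 = R, with an expected dr of at least 5:1 and the minor epimer removed by chromatography.

**Step 6**
Reactants: 12 (1R,2S,4R,6E)-1-(furan-2-yl)-2,4,6-trimethyloct-6-en-1-ol
Product: 15 (6R)-6-[(2S,4R,6E)-4,6-dimethyloct-6-en-2-yl]oxane-2,5-dione, via furan endoperoxide 13 (not isolated), via Achmatowicz lactol 14 (not isolated)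
Conditions: O2, polymer-bound rose bengal, CH2Cl2, white LEDs, −78 °C; Me2S, −78 → 20 °C; filter, evaporate; then (nBu4N)4[W10O32] (2 mol %), MeCN, 390 nm LEDs, N2, 20 °C
Reagents that add atoms: dioxygen, O=O
Why: Proposed new method: the furan is first ring-expanded by the known singlet-oxygen Achmatowicz reaction ([4+2] addition of singlet oxygen, Me2S reduction, closure of the carbinol oxygen onto the enedial, which forms the ring C–O bond), and the new part is that lactol 14 is isomerised in the same flask by decatungstate photocatalysis instead of being oxidised and reduced in separate steps: excited [W10O32]4− abstracts the weak, hydridic, doubly O-substituted allylic C6–H, the radical is delocalised over C6, C4 and the ketone oxygen, and back hydrogen transfer from the reduced polyoxometalate to C4 (the step that closes every decatungstate Giese cycle) gives a ketene hemiacetal that tautomerises to the much more stable keto-δ-lactone; the closest known reactions are the thermal iridium-hydride internal redox isomerisation of Achmatowicz lactols and decatungstate hydrogen-abstraction/back-donation epimerisations, and the carbinol stereocentre is not touched.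

**Step 7**
Reactants: 15 (6R)-6-[(2S,4R,6E)-4,6-dimethyloct-6-en-2-yl]oxane-2,5-dione
Product: 16 (5R,6R)-6-[(2S,4R,6E)-4,6-dimethyloct-6-en-2-yl]-5-hydroxyoxan-2-one
Conditions: Li[HB(sBu)3], THF, −78 °C; AcOH, −78 °C; crude product used directly
Reagents that add atoms: none
Why: Substrate-controlled ketone reduction: the bulky hydride attacks C5 from the face opposite the adjacent C6 side chain (equatorial attack) and gives the axial alcohol cis to the side chain, i.e. (5R), while the lactone is inert at −78 °C and the cold acidic quench keeps the alkoxide from translactonising.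

**Step 8**
Reactants: 16 (5R,6R)-6-[(2S,4R,6E)-4,6-dimethyloct-6-en-2-yl]-5-hydroxyoxan-2-one; 17 (diethoxyphosphoryl)acetic acid
Product: 18 (2R,3R)-2-[(2S,4R,6E)-4,6-dimethyloct-6-en-2-yl]-6-oxooxan-3-yl (diethoxyphosphoryl)acetate
Conditions: DCC, DMAP (10 mol %), CH2Cl2, 0 → 20 °C
Reagents that add atoms: none
Why: Steglich esterification of the secondary alcohol (carbodiimide activation, DMAP acyl transfer) proceeds with retention at C5, and fast acylation also blocks isomerisation of the δ-lactone to the γ-lactone.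

**Step 9**
Reactants: 19 levoglucosenone [(1S,5R)-6,8-dioxabicyclo[3.2.1]oct-2-en-4-one]; 20 bromido(2-methylprop-1-en-1-yl)magnesium
Product: 21 (1S,2R,5R)-2-(2-methylprop-1-en-1-yl)-6,8-dioxabicyclo[3.2.1]octan-4-one
Conditions: CuBr·SMe2 (10 mol %), THF, −78 → −40 °C; 1 M HCl quench
Reagents that add atoms: none
Why: Copper-catalysed conjugate addition of the alkenyl Grignard reagent to the bicyclic enone: the 1,6-anhydro bridge blocks one face, so the nucleophile enters only anti to it and sets the new centre (2R), which becomes C6′ of the target.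

**Step 10**
Reactants: 21 (1S,2R,5R)-2-(2-methylprop-1-en-1-yl)-6,8-dioxabicyclo[3.2.1]octan-4-one
Product: 23 [(2S,3R)-3-(2-methylprop-1-en-1-yl)-5-oxooxolan-2-yl]methyl formate, via Baeyer–Villiger lactone acetal 22 (not isolated)
Conditions: H2O2 (30 % aq), pH 7 phosphate buffer–THF, 40 °C; Na2S2O3 quench
Reagents that add atoms: hydrogen peroxide, OO
Why: Baeyer–Villiger oxidation with migration of the acetal carbon, followed by spontaneous transacylation of the ring oxygen onto the new lactone carbonyl, releases the former anomeric carbon as a formate; buffered neutral H2O2 forms no peracid, so the trisubstituted alkene is not epoxidised and no stereocentre is touched (partial loss of the formyl group is harmless because step 11 removes it anyway).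

**Step 11**
Reactants: 23 [(2S,3R)-3-(2-methylprop-1-en-1-yl)-5-oxooxolan-2-yl]methyl formate
Product: 24 (2S,3R)-3-(2-methylprop-1-en-1-yl)pentane-1,2,5-triol
Conditions: LiAlH4, THF, 0 → 20 °C; Fieser work-up
Reagents that add atoms: none
Why: Hydride reduction opens the lactone to the diol and cleaves the formate to the free primary alcohol, with the stereocentres untouched.

**Step 12**
Reactants: 24 (2S,3R)-3-(2-methylprop-1-en-1-yl)pentane-1,2,5-triol
Product: 26 (2R)-2-(2-methylprop-1-en-1-yl)butane-1,4-diol, via lactol 25 (not isolated)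
Conditions: NaIO4, THF–pH 7 buffer, 0 °C; then NaBH4, 0 °C
Reagents that add atoms: none
Why: Malaprade glycol cleavage removes the terminal carbon and leaves the α-alkenyl aldehyde, which is held as its five-membered lactol and reduced in the same flask before it can epimerise or move into conjugation; the bought carbinol centre is destroyed here after it has controlled C6′.

**Step 13**
Reactants: 26 (2R)-2-(2-methylprop-1-en-1-yl)butane-1,4-diol
Product: 27 (2R)-1,4-bis[(tert-butyldimethylsilyl)oxy]-2-(2-methylprop-1-en-1-yl)butane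
Conditions: TBSCl, imidazole, DMF, 20 °C
Reagents that add atoms: tert-butyl(chloro)dimethylsilane, CC(C)(C)[Si](C)(C)Cl
Why: Standard silylation of both primary alcohols.

**Step 14**
Reactants: 27 (2R)-1,4-bis[(tert-butyldimethylsilyl)oxy]-2-(2-methylprop-1-en-1-yl)butane
Product: 29 (2E,4R)-6-[(tert-butyldimethylsilyl)oxy]-4-{[(tert-butyldimethylsilyl)oxy]methyl}-2-methylhex-2-enal, via allylic alcohol 28 (not isolated)
Conditions: SeO2 (0.5 equiv), tBuOOH, CH2Cl2, 20 °C; then MnO2, CH2Cl2, 20 °C
Reagents that add atoms: tert-butyl hydroperoxide, CC(C)(C)OO; selenium dioxide, O=[Se]=O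
Why: Selenium dioxide allylic oxidation (ene reaction, then [2,3]-sigmatropic shift) attacks the gem-dimethyl terminus at the methyl trans to the chain and gives the (E)-allylic alcohol, which MnO2 takes to the (E)-enal; the allylic stereocentre sits on the other alkene carbon and is not involved.

**Step 15**
Reactants: 18 (2R,3R)-2-[(2S,4R,6E)-4,6-dimethyloct-6-en-2-yl]-6-oxooxan-3-yl (diethoxyphosphoryl)acetate; 29 (2E,4R)-6-[(tert-butyldimethylsilyl)oxy]-4-{[(tert-butyldimethylsilyl)oxy]methyl}-2-methylhex-2-enal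
Product: 30 (2R,3R)-2-[(2S,4R,6E)-4,6-dimethyloct-6-en-2-yl]-6-oxooxan-3-yl (2E,4E,6R)-8-[(tert-butyldimethylsilyl)oxy]-6-{[(tert-butyldimethylsilyl)oxy]methyl}-4-methylocta-2,4-dienoate
Conditions: LiCl, iPr2NEt, MeCN, 0 → 20 °C
Reagents that add atoms: none
Why: Horner–Wadsworth–Emmons olefination under Masamune–Roush conditions (mild amine base, lithium chelation) gives the (2E) alkene and joins the two halves without touching the lactone or any stereocentre.

**Step 16**
Reactants: 30 (2R,3R)-2-[(2S,4R,6E)-4,6-dimethyloct-6-en-2-yl]-6-oxooxan-3-yl (2E,4E,6R)-8-[(tert-butyldimethylsilyl)oxy]-6-{[(tert-butyldimethylsilyl)oxy]methyl}-4-methylocta-2,4-dienoate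
Product: 31 (2R,3R)-2-[(2S,4R,6E)-4,6-dimethyloct-6-en-2-yl]-6-oxooxan-3-yl (2E,4E,6R)-8-hydroxy-6-(hydroxymethyl)-4-methylocta-2,4-dienoate
Conditions: HF·pyridine, THF–pyridine, 0 → 20 °C
Reagents that add atoms: none
Why: Fluoride-mediated cleavage of the two primary silyl ethers under buffered, non-basic conditions leaves the lactone, the ester and the dienoate intact.

## Compound list

1 | (2R)-1-bromo-3-chloro-2-methylpropane | BrC[C@H](C)CCl | starting material
2 | (2E)-2-bromobut-2-ene | C/C=C(\C)Br | starting material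
3 | (2E,5S)-6-chloro-3,5-dimethylhex-2-ene | C/C=C(\C)C[C@H](C)CCl | intermediate
4 | tert-butyl (2S)-2-hydroxypropanoate (tert-butyl L-lactate) | C[C@H](O)C(=O)OC(C)(C)C | starting material
5 | tert-butyl (2S)-2-[(trifluoromethanesulfonyl)oxy]propanoate | C[C@H](OS(=O)(=O)C(F)(F)F)C(=O)OC(C)(C)C | intermediate
6 | chlorido[(2S,4E)-2,4-dimethylhex-4-en-1-yl]magnesium (Grignard reagent, not isolated) | C/C=C(\C)C[C@H](C)C[Mg]Cl | intermediate
7 | tert-butyl (2S,4R,6E)-2,4,6-trimethyloct-6-enoate | C/C=C(\C)C[C@H](C)C[C@H](C)C(=O)OC(C)(C)C | intermediate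
8 | (2S,4R,6E)-2,4,6-trimethyloct-6-enal | C/C=C(\C)C[C@H](C)C[C@H](C)C=O | intermediate
9 | furan | c1ccoc1 | starting material
10 | furan-2-yllithium (not isolated) | [Li]c1ccco1 | intermediate
11 | (furan-2-yl)tri(propan-2-yloxy)titanium (not isolated) | CC(C)O[Ti](OC(C)C)(OC(C)C)c1ccco1 | intermediate
12 | (1R,2S,4R,6E)-1-(furan-2-yl)-2,4,6-trimethyloct-6-en-1-ol | C/C=C(\C)C[C@H](C)C[C@H](C)[C@@H](O)c1ccco1 | intermediate
13 | furan endoperoxide, (1R,2S,4R,6E)-2,4,6-trimethyl-1-(2,3,7-trioxabicyclo[2.2.1]hept-5-en-1-yl)oct-6-en-1-ol, both bridgehead configurations (not isolated) | C/C=C(\C)C[C@H](C)C[C@H](C)[C@@H](O)C12OOC(O1)C=C2 | intermediate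
14 | Achmatowicz lactol, (2R)-2-[(2S,4R,6E)-4,6-dimethyloct-6-en-2-yl]-6-hydroxy-2H-pyran-3(6H)-one, both anomers (not isolated) | C/C=C(\C)C[C@H](C)C[C@H](C)[C@H]1OC(O)C=CC1=O | intermediate
15 | (6R)-6-[(2S,4R,6E)-4,6-dimethyloct-6-en-2-yl]oxane-2,5-dione | C/C=C(\C)C[C@H](C)C[C@H](C)[C@H]1OC(=O)CCC1=O | intermediate
16 | (5R,6R)-6-[(2S,4R,6E)-4,6-dimethyloct-6-en-2-yl]-5-hydroxyoxan-2-one (cis) | C/C=C(\C)C[C@H](C)C[C@H](C)[C@H]1OC(=O)CC[C@H]1O | intermediate
17 | (diethoxyphosphoryl)acetic acid | CCOP(=O)(CC(=O)O)OCC | starting material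
18 | (2R,3R)-2-[(2S,4R,6E)-4,6-dimethyloct-6-en-2-yl]-6-oxooxan-3-yl (diethoxyphosphoryl)acetate | C/C=C(\C)C[C@H](C)C[C@H](C)[C@H]1OC(=O)CC[C@H]1OC(=O)CP(=O)(OCC)OCC | intermediate
19 | levoglucosenone, (1S,5R)-6,8-dioxabicyclo[3.2.1]oct-2-en-4-one | O=C1C=C[C@H]2CO[C@@H]1O2 | starting material
20 | bromido(2-methylprop-1-en-1-yl)magnesium | CC(C)=C[Mg]Br | starting material
21 | (1S,2R,5R)-2-(2-methylprop-1-en-1-yl)-6,8-dioxabicyclo[3.2.1]octan-4-one | O=C1C[C@H](C=C(C)C)[C@H]2CO[C@@H]1O2 | intermediate
22 | Baeyer–Villiger lactone acetal, 5-(2-methylprop-1-en-1-yl)-2,8,9-trioxabicyclo[4.2.1]nonan-3-one, oxygen inserted between C4 and C5 of 21 with the three stereocentres as in 21 (not isolated) | O=C1C[C@H](C=C(C)C)[C@H]2CO[C@@H](O1)O2 | intermediate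
23 | [(2S,3R)-3-(2-methylprop-1-en-1-yl)-5-oxooxolan-2-yl]methyl formate | O=C1C[C@H](C=C(C)C)[C@@H](COC=O)O1 | intermediate
24 | (2S,3R)-3-(2-methylprop-1-en-1-yl)pentane-1,2,5-triol | OCC[C@H](C=C(C)C)[C@@H](CO)O | intermediate
25 | (3R)-3-(2-methylprop-1-en-1-yl)oxolan-2-ol, both anomers (not isolated) | CC(C)=C[C@H]1CCOC1O | intermediate
26 | (2R)-2-(2-methylprop-1-en-1-yl)butane-1,4-diol | CC(C)=C[C@H](CO)CCO | intermediate
27 | (2R)-1,4-bis[(tert-butyldimethylsilyl)oxy]-2-(2-methylprop-1-en-1-yl)butane | CC(C)=C[C@H](CO[Si](C)(C)C(C)(C)C)CCO[Si](C)(C)C(C)(C)C | intermediate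
28 | (2E,4R)-6-[(tert-butyldimethylsilyl)oxy]-4-{[(tert-butyldimethylsilyl)oxy]methyl}-2-methylhex-2-en-1-ol (not isolated) | OC/C(C)=C/[C@H](CO[Si](C)(C)C(C)(C)C)CCO[Si](C)(C)C(C)(C)C | intermediate
29 | (2E,4R)-6-[(tert-butyldimethylsilyl)oxy]-4-{[(tert-butyldimethylsilyl)oxy]methyl}-2-methylhex-2-enal | O=C/C(C)=C/[C@H](CO[Si](C)(C)C(C)(C)C)CCO[Si](C)(C)C(C)(C)C | intermediate
30 | (2R,3R)-2-[(2S,4R,6E)-4,6-dimethyloct-6-en-2-yl]-6-oxooxan-3-yl (2E,4E,6R)-8-[(tert-butyldimethylsilyl)oxy]-6-{[(tert-butyldimethylsilyl)oxy]methyl}-4-methylocta-2,4-dienoate | C/C=C(\C)C[C@H](C)C[C@H](C)[C@H]1OC(=O)CC[C@H]1OC(=O)/C=C/C(C)=C/[C@H](CO[Si](C)(C)C(C)(C)C)CCO[Si](C)(C)C(C)(C)C | intermediate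
31 | (2R,3R)-2-[(2S,4R,6E)-4,6-dimethyloct-6-en-2-yl]-6-oxooxan-3-yl (2E,4E,6R)-8-hydroxy-6-(hydroxymethyl)-4-methylocta-2,4-dienoate | C/C=C(\C)C[C@H](C)C[C@H](C)[C@H]1OC(=O)CC[C@H]1OC(=O)/C=C/C(C)=C/[C@H](CO)CCO | target

## Step count and risks

Total steps: 16. Longest linear sequence: 9 (steps 1, 3, 4, 5, 6, 7, 8, 15, 16). The enal branch (steps 9–14) joins at step 15.

**Step 5 (Felkin selectivity of the furyl addition).** The two arms at the α-carbon (CH3 versus CH2R) differ only moderately, so the dr may be lower than hoped. The fallback sets out from 8 and comes back at 12, and uses a reduction/inversion pair in place of a selective addition. Plain 2-furyllithium 10 is added to 8 without regard to selectivity, giving 12 together with its C1 epimer (1S,2S,4R,6E)-1-(furan-2-yl)-2,4,6-trimethyloct-6-en-1-ol F1. MnO2 oxidises both to the ketone (2S,4R,6E)-1-(furan-2-yl)-2,4,6-trimethyloct-6-en-1-one F2. Li[HB(sBu)3] at −78 °C reduces F2 under Felkin–Anh control to F1 alone, because the large furyl group now stays on carbon and the anti carbinol is formed. Mitsunobu inversion with 4-nitrobenzoic acid (PPh3, diisopropyl azodicarboxylate) gives (1R,2S,4R,6E)-1-(furan-2-yl)-2,4,6-trimethyloct-6-en-1-yl 4-nitrobenzoate F3, and K2CO3/MeOH releases 12.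

**Step 6 (the proposed photochemical ring expansion/redox isomerisation).** The risks are: singlet-oxygen ene reaction at the side-chain alkene; decatungstate hydrogen abstraction at the allylic or tertiary C–H bonds of the side chain, with E/Z or stereocentre scrambling; and back-transfer simply returning 14. The fallback uses only known chemistry, sets out from 12 and comes back at 15. A hydroxyl-directed Achmatowicz rearrangement with VO(acac)2 (cat.) and tBuOOH gives 14, which is isolated. Oxidation with CrO3/H2SO4 in acetone at 0 °C gives the enedione (6R)-6-[(2S,4R,6E)-4,6-dimethyloct-6-en-2-yl]-2H-pyran-2,5(6H)-dione F4. Conjugate reduction with Zn/AcOH then gives 15.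

**Step 7 (cis-selective reduction and survival of the hydroxy δ-lactone).** The alkoxide can translactonise to the γ-lactone, and the cis selectivity may be incomplete.

## Further compounds

F1 | step 5 | (1S,2S,4R,6E)-1-(furan-2-yl)-2,4,6-trimethyloct-6-en-1-ol | C/C=C(\C)C[C@H](C)C[C@H](C)[C@H](O)c1ccco1
F2 | step 5 | (2S,4R,6E)-1-(furan-2-yl)-2,4,6-trimethyloct-6-en-1-one | C/C=C(\C)C[C@H](C)C[C@H](C)C(=O)c1ccco1
F3 | step 5 | (1R,2S,4R,6E)-1-(furan-2-yl)-2,4,6-trimethyloct-6-en-1-yl 4-nitrobenzoate | C/C=C(\C)C[C@H](C)C[C@H](C)[C@@H](OC(=O)c1ccc(cc1)[N+](=O)[O-])c1ccco1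
F4 | step 6 | (6R)-6-[(2S,4R,6E)-4,6-dimethyloct-6-en-2-yl]-2H-pyran-2,5(6H)-dione | C/C=C(\C)C[C@H](C)C[C@H](C)[C@H]1OC(=O)C=CC1=O
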